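**Retrosynthetic overview**
- Oxonane (last ring): C6–C7 bond by intramolecular Nozaki–Hiyama–Kishi coupling of a 2-iodoallyl/aldehyde pair; the C4 octanoate is put on just before.
- Oxepane and tetrahydrofuran in one flask from a monocyclic epoxy diol: the C16 hydroxyl opens the C3–C4 epoxide (O–C3), then a Prins cyclisation with 3-iodobut-3-enal (O–C9, C9–C10) ends with capture of the C11 cation as the alcohol.
- Epoxy diol: C15 by hydroboration of the isopropenyl group; C10=C11 alkene by reductive 1,3-transposition of the carvone enone.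
- C1–C2: anti aldol of (R)-carvone with a cis-epoxy aldehyde (Z-selective olefination, Sharpless epoxidation).
- Ring order: cyclohexane (from carvone) → oxepane and tetrahydrofuran together → oxonane.

Positions are given in eunicellane numbering: ring carbons C1 and C10–C14, chain C2–C9, C15–C17 from the isopropenyl group, methyls C18–C20.
Assumption: 3-[(tert-butyldiphenylsilyl)oxy]propanal (1) is bought as a catalogue compound; if not, it is two routine steps from propane-1,3-diol.

**Step 1**
Reactants: 1 3-[(tert-butyldiphenylsilyl)oxy]propanal; 2 ethyl 2-[bis(2,2,2-trifluoroethoxy)phosphoryl]propanoate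
Product: 3 ethyl (2Z)-5-[(tert-butyldiphenylsilyl)oxy]-2-methylpent-2-enoate
Conditions: KN(SiMe3)2, 18-crown-6, THF, −78 °C
Reagents that add atoms: none
Why: Still–Gennari olefination; the electron-poor phosphonate under dissociating conditions eliminates fast from the kinetic adduct and gives the (Z)-trisubstituted enoate (no stereocentre formed).

**Step 2**
Reactants: 3 ethyl (2Z)-5-[(tert-butyldiphenylsilyl)oxy]-2-methylpent-2-enoate
Product: 4 (2Z)-5-[(tert-butyldiphenylsilyl)oxy]-2-methylpent-2-en-1-ol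
Conditions: iBu2AlH (2.2 equiv), CH2Cl2, −78 → 0 °C; Rochelle salt work-up
Reagents that add atoms: none
Why: 1,2-reduction of the enoate by the aluminium hydride gives the allylic alcohol with the Z geometry kept.

**Step 3**
Reactants: 4 (2Z)-5-[(tert-butyldiphenylsilyl)oxy]-2-methylpent-2-en-1-ol
Product: 5 [(2S,3R)-3-{2-[(tert-butyldiphenylsilyl)oxy]ethyl}-2-methyloxiran-2-yl]methanol (cis-epoxide)
Conditions: Ti(OiPr)4 (0.2 equiv), L-(+)-diethyl tartrate (0.24 equiv), tBuOOH, 4 Å molecular sieves, CH2Cl2, −20 °C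
Reagents that add atoms: tert-butyl hydroperoxide, CC(C)(C)OO
Why: Katsuki–Sharpless asymmetric epoxidation; the L-(+)-tartrate complex delivers oxygen to the face that gives the (2S,3R) cis-epoxide, which fixes C4 (final) and C3 (inverted on purpose in step 11).

**Step 4**
Reactants: 5 [(2S,3R)-3-{2-[(tert-butyldiphenylsilyl)oxy]ethyl}-2-methyloxiran-2-yl]methanol
Product: 6 (2R,3R)-3-{2-[(tert-butyldiphenylsilyl)oxy]ethyl}-2-methyloxirane-2-carbaldehyde
Conditions: Dess–Martin periodinane, pyridine, CH2Cl2, 0 °C → rt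
Reagents that add atoms: none
Why: Dess–Martin oxidation of the primary alcohol; the α-carbon is quaternary, so the epoxy aldehyde cannot epimerise.

**Step 5**
Reactants: 7 (R)-(−)-carvone; 6 (2R,3R)-3-{2-[(tert-butyldiphenylsilyl)oxy]ethyl}-2-methyloxirane-2-carbaldehyde
Product: 9 (5R,6R)-6-[(S)-hydroxy{(2S,3R)-3-[2-(tert-butyldiphenylsilyloxy)ethyl]-2-methyloxiran-2-yl}methyl]-2-methyl-5-(prop-1-en-2-yl)cyclohex-2-en-1-one, via dicyclohexylboron dienolate 8 (not isolated)
Conditions: (c-Hex)2BCl, Et3N, Et2O, 0 °C; 6, −78 → −20 °C; then MeOH, pH 7 buffer, 30% H2O2, 0 °C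
Reagents that add atoms: none
Why: Boron aldol reaction through a Zimmerman–Traxler chair; the ring-locked E-enolate gives the anti aldol (C1/C2), the aldehyde is attacked trans to the isopropenyl group at C1 and on its Cornforth/Felkin face (new OH anti to the epoxide oxygen), so all three elements are matched.

**Step 6**
Reactants: 9 the aldol adduct
Product: 10 4-methylbenzenesulfonohydrazone of 9 (all stereocentres as in 9)
Conditions: TsNHNH2 (1.2 equiv), EtOH, rt
Reagents that add atoms: 4-methylbenzenesulfonohydrazide, NNS(=O)(=O)c1ccc(C)cc1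
Why: Plain hydrazone condensation at the enone carbonyl; neutral conditions leave the β-hydroxy group and the epoxide alone.

**Step 7**
Reactants: 10 the tosylhydrazone
Product: 12 (S)-[(1R,6R)-3-methyl-6-(prop-1-en-2-yl)cyclohex-2-en-1-yl]{(2S,3R)-3-[2-(tert-butyldiphenylsilyloxy)ethyl]-2-methyloxiran-2-yl}methanol, via allylic diazene 11 (not isolated)
Conditions: catecholborane (3 equiv), CHCl3, 0 °C; then NaOAc·3H2O, 60 °C
Reagents that add atoms: none
Why: Kabalka reductive 1,3-transposition; hydride adds to C=N, sulfinate loss gives the allylic diazene, and its retro-ene loss of N2 puts hydrogen on C12 and the alkene at C10=C11 without touching any stereocentre.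

**Step 8**
Reactants: 12 the diene epoxy alcohol
Product: 13 (2R)-2-[(1S,2S)-2-[(S)-hydroxy{(2S,3R)-3-[2-(tert-butyldiphenylsilyloxy)ethyl]-2-methyloxiran-2-yl}methyl]-4-methylcyclohex-3-en-1-yl]propan-1-ol
Conditions: 9-BBN (3 equiv), THF, 0 °C → rt; then 3 M aq NaOAc, 30% H2O2, 0 °C → rt
Reagents that add atoms: hydrogen peroxide, OO
Why: Hydroboration–oxidation; 9-BBN takes the 1,1-disubstituted alkene over the trisubstituted ring alkene, and with C14–H eclipsing the alkene it adds to the face turned away from the branched C1 substituent, which gives 15R (about 5:1 expected; minor epimer removed by chromatography).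

**Step 9**
Reactants: 14 but-3-yn-1-ol
Product: 15 3-iodobut-3-en-1-ol
Conditions: NaI, Me3SiCl, H2O, MeCN, rt
Reagents that add atoms: sodium iodide, [Na+].[I-]
Why: Markovnikov addition of HI generated in the flask to the terminal alkyne gives the 2-iodoalkene.

**Step 10**
Reactants: 15 3-iodobut-3-en-1-ol
Product: 16 3-iodobut-3-enal
Conditions: Dess–Martin periodinane, CH2Cl2, 0 °C; filtered cold and used at once
Reagents that add atoms: none
Why: Dess–Martin oxidation under neutral conditions gives the β,γ-unsaturated aldehyde without conjugation if it is not stored.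

**Step 11**
Reactants: 13 the epoxy diol; 16 3-iodobut-3-enal
Product: 19 tricyclic diol (cyclohexane/tetrahydrofuran/oxepane core; 4-OH; 11-OH; 9-(2-iodoprop-2-enyl); C6 silyl ether; all nine stereocentres as in the target), via oxepane diol 17 (not isolated), via tertiary trifluoroacetate 18 (not isolated)
Conditions: CSA (0.2 equiv), CH2Cl2, 0 °C; then 16 (1.5 equiv), CF3CO2H (10 equiv), −20 °C; then sat. aq NaHCO3, MeOH, rt
Reagents that add atoms: trifluoroacetic acid, OC(=O)C(F)(F)F
Why: Proposed new method: acid opens the epoxide at its methyl-bearing carbon C3 by 7-exo attack of the C16 hydroxyl with inversion (closest known: acid-mediated hydroxy-epoxide cyclisations to oxepanes at tertiary epoxide carbons), then the C2 hydroxyl and 16 form an E-oxocarbenium ion that the C10=C11 alkene attacks on the face carrying C2 (closest known: Prins and Prins–pinacol routes to 2,5-cis-tetrahydrofurans), which places C8 pseudo-equatorial (9S) and fuses the rings cis (10R), and the tertiary C11 cation is captured axially, anti to the new bond, by trifluoroacetate, whose ester is cleaved in the work-up to the 11S alcohol.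

**Step 12**
Reactants: 19 the tricyclic diol
Product: 20 4-O-octanoyl derivative of 19
Conditions: octanoyl chloride, pyridine, DMAP (cat.), CH2Cl2, 0 °C → rt
Reagents that add atoms: octanoyl chloride, CCCCCCCC(=O)Cl
Why: DMAP-catalysed acylation takes the secondary C4 hydroxyl; the tertiary C11 hydroxyl does not react under these conditions.

**Step 13**
Reactants: 20 the octanoate
Product: 21 primary C6 alcohol (silyl group removed; otherwise as 20)
Conditions: HF·pyridine, pyridine, THF, 0 °C → rt
Reagents that add atoms: none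
Why: Fluoride-driven desilylation; the mildly acidic medium prevents migration of the octanoyl group to the new primary hydroxyl.

**Step 14**
Reactants: 21 the primary alcohol
Product: 22 C6 aldehyde (3-acyloxy aldehyde bearing the 2-iodoallyl group)
Conditions: Dess–Martin periodinane, pyridine, CH2Cl2, 0 °C
Reagents that add atoms: none
Why: Dess–Martin oxidation stops at the aldehyde, and the buffered, non-basic medium avoids β-elimination of the octanoate.

**Step 15**
Reactants: 22 the iodo aldehyde
Product: 23 the target CNP0398453.2 (1S,2S,3S,4R,6R,9S,10R,11S,14S,15R)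
Conditions: CrCl2 (10 equiv), NiCl2 (0.1 equiv), DMSO, rt, 2 mM
Reagents that add atoms: none
Why: Intramolecular Nozaki–Hiyama–Kishi reaction; the alkenyl chromium species formed via nickel adds to the aldehyde to close the oxonane and give the 2-methylene alcohol, with the conformation of the forming nine-membered ring expected to favour the 6R carbinol, and the ester and free tertiary alcohol are tolerated.

**Compound list**
1 | 3-[(tert-butyldiphenylsilyl)oxy]propanal | O=CCCO[Si](c1ccccc1)(c1ccccc1)C(C)(C)C | starting material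
2 | ethyl 2-[bis(2,2,2-trifluoroethoxy)phosphoryl]propanoate | CCOC(=O)C(C)P(=O)(OCC(F)(F)F)OCC(F)(F)F | starting material
3 | ethyl (2Z)-5-[(tert-butyldiphenylsilyl)oxy]-2-methylpent-2-enoate | CCOC(=O)/C(C)=C\CCO[Si](c1ccccc1)(c1ccccc1)C(C)(C)C | intermediate
4 | (2Z)-5-[(tert-butyldiphenylsilyl)oxy]-2-methylpent-2-en-1-ol | OC/C(C)=C\CCO[Si](c1ccccc1)(c1ccccc1)C(C)(C)C | intermediate
5 | [(2S,3R)-3-{2-[(tert-butyldiphenylsilyl)oxy]ethyl}-2-methyloxiran-2-yl]methanol | OC[C@]1(C)O[C@@H]1CCO[Si](c1ccccc1)(c1ccccc1)C(C)(C)C | intermediate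
6 | (2R,3R)-3-{2-[(tert-butyldiphenylsilyl)oxy]ethyl}-2-methyloxirane-2-carbaldehyde | O=C[C@]1(C)O[C@@H]1CCO[Si](c1ccccc1)(c1ccccc1)C(C)(C)C | intermediate
7 | (R)-(−)-carvone | CC1=CC[C@H](CC1=O)C(C)=C | starting material
8 | dicyclohexylboron dienolate of carvone | CC1=CC[C@H](C=C1OB(C2CCCCC2)C2CCCCC2)C(C)=C | intermediate
9 | aldol adduct, (5R,6R)-enone with (S)-carbinol and (2S,3R)-epoxide | O[C@@H]([C@@H]1C(=O)C(C)=CC[C@H]1C(C)=C)[C@]1(C)O[C@@H]1CCO[Si](c1ccccc1)(c1ccccc1)C(C)(C)C | intermediate
10 | tosylhydrazone of 9 | O[C@@H]([C@@H]1C(=NNS(=O)(=O)c2ccc(C)cc2)C(C)=CC[C@H]1C(C)=C)[C@]1(C)O[C@@H]1CCO[Si](c1ccccc1)(c1ccccc1)C(C)(C)C | intermediate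
11 | allylic diazene (configuration at the N-bearing carbon not defined and lost in the next event) | O[C@@H]([C@@H]1C(N=N)C(C)=CC[C@H]1C(C)=C)[C@]1(C)O[C@@H]1CCO[Si](c1ccccc1)(c1ccccc1)C(C)(C)C | intermediate
12 | (S)-[(1R,6R)-3-methyl-6-(prop-1-en-2-yl)cyclohex-2-en-1-yl][(2S,3R)-epoxide]methanol | O[C@@H]([C@@H]1C=C(C)CC[C@H]1C(C)=C)[C@]1(C)O[C@@H]1CCO[Si](c1ccccc1)(c1ccccc1)C(C)(C)C | intermediate
13 | epoxy diol with (15R)-CH(CH3)CH2OH side chain | O[C@@H]([C@@H]1C=C(C)CC[C@H]1[C@@H](C)CO)[C@]1(C)O[C@@H]1CCO[Si](c1ccccc1)(c1ccccc1)C(C)(C)C | intermediate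
14 | but-3-yn-1-ol | C#CCCO | starting material
15 | 3-iodobut-3-en-1-ol | C=C(I)CCO | intermediate
16 | 3-iodobut-3-enal | C=C(I)CC=O | intermediate
17 | oxepane diol (trans-fused cyclohexene–oxepane; 2-OH and 4-OH free) | O[C@H]1[C@@H]2C=C(C)CC[C@H]2[C@@H](C)CO[C@@]1(C)[C@H](O)CCO[Si](c1ccccc1)(c1ccccc1)C(C)(C)C | intermediate
18 | C11 trifluoroacetate of 19 | C=C(I)C[C@@H]2O[C@H]3[C@H]4[C@@H](CC[C@](C)(OC(=O)C(F)(F)F)[C@H]42)[C@@H](C)CO[C@@]3(C)[C@H](O)CCO[Si](c1ccccc1)(c1ccccc1)C(C)(C)C | intermediate
19 | tricyclic diol with 2-iodoallyl group on C9 | C=C(I)C[C@@H]2O[C@H]3[C@H]4[C@@H](CC[C@](C)(O)[C@H]42)[C@@H](C)CO[C@@]3(C)[C@H](O)CCO[Si](c1ccccc1)(c1ccccc1)C(C)(C)C | intermediate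
20 | 4-O-octanoate of 19 | C=C(I)C[C@@H]2O[C@H]3[C@H]4[C@@H](CC[C@](C)(O)[C@H]42)[C@@H](C)CO[C@@]3(C)[C@H](OC(=O)CCCCCCC)CCO[Si](c1ccccc1)(c1ccccc1)C(C)(C)C | intermediate
21 | primary C6 alcohol | C=C(I)C[C@@H]2O[C@H]3[C@H]4[C@@H](CC[C@](C)(O)[C@H]42)[C@@H](C)CO[C@@]3(C)[C@H](OC(=O)CCCCCCC)CCO | intermediate
22 | C6 aldehyde | C=C(I)C[C@@H]2O[C@H]3[C@H]4[C@@H](CC[C@](C)(O)[C@H]42)[C@@H](C)CO[C@@]3(C)[C@H](OC(=O)CCCCCCC)CC=O | intermediate
23 | CNP0398453.2 | C=C1C[C@@H]2O[C@H]3[C@H]4[C@@H](CC[C@](C)(O)[C@H]42)[C@@H](C)CO[C@@]3(C)[C@H](OC(=O)CCCCCCC)C[C@H]1O | target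

**Count**
Total steps: 15. Longest linear sequence: 13 (steps 1–8 and 11–15); steps 9–10 make the side fragment 16.

**Steps most likely to fail, each with a fallback**

Step 11 (double cyclisation). The oxepane closure can lose to epoxide rearrangement, and the C11 cation can eliminate instead of being captured. The fallback sets out from 13 and separates the two ring closures with a different termination. CSA alone gives 17, which is isolated. Its 2,4-diol is condensed with 16 (PPTS, MgSO4) to the 1,3-dioxane acetal F1. SnCl4 at −78 °C opens the acetal and the Prins cyclisation ends by chloride capture to give the tertiary chloride F2. AgOTf in aqueous acetone hydrolyses F2 by ionisation, and water enters on the open axial face. The fallback comes back to the route at 19.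

Step 8 (C15 by hydroboration). Substrate control over the exocyclic centre may be poor. The fallback sets out from 12 and sets C15 inside a ring instead. The C2 hydroxyl is silylated with (Me2SiH)2NH to the dimethylsilyl ether F3. RhCl(PPh3)3-catalysed intramolecular hydrosilylation of the isopropenyl group gives the seven-membered cyclic siloxane F4. Tamao–Fleming oxidation (H2O2, KF, KHCO3) cleaves both Si–C and Si–O bonds and returns to the route at 13.

Step 10 (aldehyde 16). The β,γ-unsaturated iodo aldehyde may slip into conjugation before or during the acid step. The fallback sets out from 13 and brings in the vinyl iodide after the cyclisation. Commercial 4-(trimethylsilyl)but-3-yn-1-ol is oxidised (Dess–Martin) to 4-(trimethylsilyl)but-3-ynal F5, which is used in place of 16 under the step 11 conditions to give the silyl alkyne tricyclic diol F6. K2CO3 in MeOH removes the silyl group to give the terminal alkyne F7. B-iodo-9-BBN followed by AcOH adds HI across the alkyne in the Markovnikov sense, and the fallback comes back to the route at 19.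

**Further compounds**
F1 | step 11 | 1,3-dioxane acetal of 17 with 16 across O2 and O4 (acetal carbon configuration not defined) | C=C(I)CC1O[C@H]2[C@@H]3C=C(C)CC[C@H]3[C@@H](C)CO[C@@]2(C)[C@@H](CCO[Si](c2ccccc2)(c2ccccc2)C(C)(C)C)O1
F2 | step 11 | C11 tertiary chloride analogue of 19 | C=C(I)C[C@@H]2O[C@H]3[C@H]4[C@@H](CC[C@](C)(Cl)[C@H]42)[C@@H](C)CO[C@@]3(C)[C@H](O)CCO[Si](c1ccccc1)(c1ccccc1)C(C)(C)C
F3 | step 8 | dimethylsilyl ether of 12 at the C2 oxygen | C[SiH](C)O[C@@H]([C@@H]1C=C(C)CC[C@H]1C(C)=C)[C@]1(C)O[C@@H]1CCO[Si](c1ccccc1)(c1ccccc1)C(C)(C)C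
F4 | step 8 | seven-membered cyclic siloxane (Si bonded to C16 and O2; 15R) | C[Si]1(C)C[C@H](C)[C@@H]2CCC(C)=C[C@H]2[C@H](O1)[C@]1(C)O[C@@H]1CCO[Si](c1ccccc1)(c1ccccc1)C(C)(C)C
F5 | step 10 | 4-(trimethylsilyl)but-3-ynal | C[Si](C)(C)C#CCC=O
F6 | step 10 | silyl alkyne analogue of 19 (3-(trimethylsilyl)prop-2-ynyl on C9) | C[Si](C)(C)C#CC[C@@H]2O[C@H]3[C@H]4[C@@H](CC[C@](C)(O)[C@H]42)[C@@H](C)CO[C@@]3(C)[C@H](O)CCO[Si](c1ccccc1)(c1ccccc1)C(C)(C)C
F7 | step 10 | terminal alkyne analogue of 19 (prop-2-ynyl on C9) | C#CC[C@@H]2O[C@H]3[C@H]4[C@@H](CC[C@](C)(O)[C@H]42)[C@@H](C)CO[C@@]3(C)[C@H](O)CCO[Si](c1ccccc1)(c1ccccc1)C(C)(C)C
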